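No rate constant is given, so one is built from the readings.

| flask | starting material | time |
|---|---|---|
| larch | 150 mM |  |
| maple | 75.0 mM |  |
| cedar | 33.0 mM | 12 h |

| run | time / h | [product] / mM |
|---|---|---|
| larch run | 0.48 | 5.6 |
| larch run | 0.76 | 9.7 |
| larch run | 1.2 | 14.9 |
| larch run | 1.9 | 23.2 |
| larch run | 3.0 | 36.7 |
| larch run | 4.8 | 56.7 |
| larch run | 7.6 | 84.1 |
| larch run | 12 | 116.9 |
| maple run | 0.48 | 2.8 |
| maple run | 0.76 | 4.6 |
| maple run | 1.2 | 5.9 |
| maple run | 1.9 | 10.5 |
| maple run | 3.0 | 15.5 |
| maple run | 4.8 | 24.1 |
| maple run | 7.6 | 35.0 |
| maple run | 12 | 47.9 |

(standard deviation of a reading: 0.4 mM)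

1. the exponent of [starting material] in the starting rate at the charge of the larch run (at the point where two percent of the starting material have become product) (one fixed amount of product, the same in the runs compared)
2. product in the cedar run at 12 h, as a share of the starting material charged
3. which of these the readings show (the product speeds the reaction / nothing beyond the main steps / the product decays / two substrates go astray together)

- Overall: starting material -> product.
- Constant volume, constant temperature.
- Readings of a species count what is bound in complexes too.
- An order is taken over about fifteen percent of the charge, up and down.

Step 1. The running constant q is ln(charge / (charge − c(product))) / time, the pseudo-first-order constant of a flask. In the maple run at 12 h it is 0.0848 h⁻¹, up from 0.0772 h⁻¹ at 3.0 h. In the larch run it climbs from 0.0935 h⁻¹ to 0.126 h⁻¹. A rising q points to help from the product.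

Step 2. At nearly equal product, the mean rate up to 10.5 mM in the maple run is 0.433 of the mean rate up to 9.7 mM in the larch run. This ratio, read from scattered readings, gives an order of 1.21.

Step 3, upper bound. Scaling the maple q to the cedar charge with that order gives 0.0715 h⁻¹, a share of 57.6 %. This is taken as the high end, since the cedar flask can hold at most 33.0 mM of product, less than the 47.9 mM read in the maple run.

Step 4, lower bound. Carrying the larch-to-maple fall of q at 12 h down to cedar gives 0.0531 h⁻¹, a share of 47.1 %. This is taken as the low end, since q rises less over the maple run than over the larch run, so less of that rise remains to be lost on the way to the cedar flask.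

The forecast gives 1.2, 55 % and "the product speeds the reaction", reasoning “so the product is accelerating the reaction”. Its share lies inside the bracket.

The flask gives 1.2, 50.5 % and "the product speeds the reaction".

    2 starting material ⇌ substrate dimer, settled at all times (22.70 L mol⁻¹)
    substrate dimer → product + starting material (0.2473 h⁻¹)
    starting material + product → 2 product (1.760 L mol⁻¹ h⁻¹)

The cedar q comes to 0.0586 h⁻¹, inside the bracket. With the step of starting material and product taken away, the cedar run falls from 50.5 % to 44.6 %. The answer "the product speeds the reaction" would turn wrong in that run, whose q of 0.0493 h⁻¹ lies below the low end of 0.0531 h⁻¹.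

Readings and results are simulated from invented constants; the scatter is artificial.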